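Retrosynthetic cuts: O–C16 and C13–C16 of the butenolide (carbonylative lactonisation), C9–C11 (side-chain organometallic onto a C9 ketone), C8–C17 (Wittig homologation of a C8 ketone), C4–C18 (enolate methylation), and last C1–C10 together with C4–C5 (Diels–Alder).
Enabling feature: ring B (C5–C10) with the C10 methyl and oxygen on C8 and C9 has the pattern of 2-methoxy-6-methyl-1,4-benzoquinone, whose methyl-bearing C5=C10 bond is a dienophile; C1–C4 with C19 and the C3 oxygen are a 3-silyloxypenta-2,4-dienoate.
Forward order: ring B enters as the quinone and ring A closes in the cycloaddition; then C9 takes the side chain, the C6 oxygen is removed, C8 is homologated to C17, C18 is added, and the butenolide ring closes last.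
Stereochemistry: C10 from the chiral titanium Lewis acid in the cycloaddition; C5 by enolate protonation anti to the C10 methyl; C9 and C8 by protonation and equilibration to the equatorial positions; C4 by methylation anti to the C10 methyl; C3 by axial hydride delivery.
Key step: step 5

Remark: labdane numbering is used throughout (ring A = C1–C5 and C10; ring B = C5–C10; side chain C11–C16; C17 on C8; C18 and C19 on C4; C20 on C10), and α/β refer to the usual drawing in which the C10 methyl (C20) is α.
Assumption: the enantiomer of the BINOL-derived titanium Lewis acid is chosen to expose the quinone face that gives the adduct with C20 α.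

Step 1
Reactants: 1 2-methoxy-6-methylphenol
Product: 2 2-methoxy-6-methyl-1,4-benzoquinone
Conditions: O2 (1 atm), Co(salen) (C16H14CoN2O2, 5 mol %), DMF, 23 °C
Reagents that add atoms: dioxygen O=O
Why: Cobalt-salen-catalysed aerobic oxidation of a 2,6-disubstituted phenol runs through the phenoxyl radical and should give the p-quinone, because the para carbon is the only free position activated by the phenol oxygen.

Step 2
Reactants: 3 methyl acetate; 4 acrolein
Product: 6 methyl 3-hydroxypent-4-enoate (racemic), via lithium enolate of methyl acetate 5 (not isolated)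
Conditions: LiN(iPr)2, THF, −78 °C; then 4, −78 °C; H2O
Reagents that add atoms: none
Why: Directed aldol addition of the preformed lithium ester enolate to the aldehyde carbonyl is fast at −78 °C and should favour 1,2- over 1,4-addition, and the racemic carbinol centre disappears in step 3.

Step 3
Reactants: 6 methyl 3-hydroxypent-4-enoate
Product: 7 methyl 3-oxopent-4-enoate
Conditions: CrO3, H2SO4, acetone, 0 °C
Reagents that add atoms: none
Why: Jones oxidation should convert the secondary allylic alcohol into the vinyl ketone without touching the ester, and the polymerisation-prone β-keto ester is used at once.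

Step 4
Reactants: 7 methyl 3-oxopent-4-enoate
Product: 8 methyl (2Z)-3-(tert-butyldimethylsilyloxy)penta-2,4-dienoate
Conditions: TBSOTf, Et3N, CH2Cl2, 0 °C
Reagents that add atoms: tert-butyldimethylsilyl trifluoromethanesulfonate CC(C)(C)[Si](C)(C)OS(=O)(=O)C(F)(F)F
Why: O-silylation of the enolised β-keto ester (soft enolisation) should give the (Z)-silyl dienol ether, because the enol oxygen is held cis to the ester carbonyl when it is trapped.

Step 5
Reactants: 2 2-methoxy-6-methyl-1,4-benzoquinone; 8 methyl (2Z)-3-(tert-butyldimethylsilyloxy)penta-2,4-dienoate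
Product: 9 cis-fused endo adduct (2-ene-3-OTBS; 4β-CO2CH3; 5α-H; 10α-CH3; 8-methoxy-7-ene-6,9-dione)
Conditions: BINOL (12 mol %, antipode chosen for (10R)-9), TiCl2(OiPr)2 (10 mol %), 4 Å molecular sieves, CH2Cl2, −40 °C
Reagents that add atoms: none
Why: Two-point binding of the titanium centre to the C9 carbonyl and the C8 methoxy oxygen lowers the LUMO of the methyl-bearing C5=C10 bond and makes C5 its electrophilic end, while the donor-substituted C7=C8 bond stays inert, and the electron-rich 2-silyloxydiene then adds in a concerted, suprafacial endo [4+2] cycloaddition. The closest known reaction type is the chiral-Lewis-acid-catalysed Diels–Alder reaction of 2-alkoxy-1,4-benzoquinones and their monoketals with 2-silyloxydienes. Ring A is closed intermolecularly as a six-membered ring by forming C4–C5 and C1–C10 in the same step, which makes the ring fusion cis. C10 is set by the BINOL ligand, which leaves one face of the chelated quinone open; C5 follows from suprafacial addition (H cis to the C10 methyl) and C4 from the endo transition state together with the (Z)-diene, whose ester sits outside. The step needs regiochemistry (siloxy-activated terminus C4 to C5, C1 to C10), site selectivity and enantioface selectivity; the first two come from the chelate and the deactivating methoxy group, the last from the ligand. Only C10 has to survive, because C4 and C5 are reset in steps 6, 7 and 16.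

Step 6
Reactants: 9 cis-fused endo adduct
Product: 10 conjugated silyl enol ether (3-ene-3-OTBS-4-CO2CH3; 5α-H; ring B as in 9)
Conditions: DBU (0.2 equiv), CH2Cl2, 23 °C
Reagents that add atoms: none
Why: Base-catalysed prototropic isomerisation through the ester dienolate should move the enol ether double bond from C2=C3 to C3=C4, into push–pull conjugation with the ester, which makes C4 planar and parks the ring A keto ester in a form inert to the later base, hydride and organometallic steps, while any epimerisation at C5 is corrected in step 7.

Step 7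
Reactants: 10 conjugated silyl enol ether
Product: 12 trans-fused enedione (5β-H epimer of 10), via potassium enolate 11 (not isolated)
Conditions: KN(SiMe3)2 (1.05 equiv), THF, −78 °C; then AcOH, −78 °C
Reagents that add atoms: none
Why: Kinetic deprotonation of the only ketone α-hydrogen (C5–H) followed by kinetic enolate protonation from the β face, opposite the adjacent pseudoaxial C10 methyl and unhindered by the now planar C4, should place the C5 hydrogen trans to the methyl group, as in the classical base–acid isomerisation of cis-fused angular-methyl quinone adducts.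

Step 8
Reactants: 13 tert-butyldimethyl(prop-2-yn-1-yloxy)silane; 14 oxirane
Product: 16 5-(tert-butyldimethylsilyloxy)pent-3-yn-1-ol, via lithium acetylide 15 (not isolated)
Conditions: n-BuLi, THF, −78 °C; then 14, DMPU, −78 to 23 °C; H2O
Reagents that add atoms: none
Why: SN2 opening of the epoxide by the lithium acetylide (alkynylation) should give the homopropargylic alcohol that holds C11 to C15 of the side chain.

Step 9
Reactants: 16 5-(tert-butyldimethylsilyloxy)pent-3-yn-1-ol
Product: 17 5-bromo-1-(tert-butyldimethylsilyloxy)pent-2-yne
Conditions: CBr4, PPh3, CH2Cl2, 0 °C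
Reagents that add atoms: tetrabromomethane BrC(Br)(Br)Br
Why: The Appel reaction replaces the primary hydroxyl by bromide under neutral conditions that leave the silyl ether and the alkyne untouched.

Step 10
Reactants: 12 trans-fused enedione; 17 5-bromo-1-(tert-butyldimethylsilyloxy)pent-2-yne
Product: 20 C9 carbinol (9α-OH; 9β-CH2CH2C≡CCH2OTBS; 8-methoxy-7-en-6-one), via Grignard reagent 18 (not isolated), via organocerium reagent 19 (not isolated)
Conditions: 17, Mg, THF, 23 °C; CeCl3, THF, −78 °C; then 12, −78 °C; H2O
Reagents that add atoms: none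
Why: 1,2-Addition of the weakly basic organocerium reagent should occur at the C9 ketone, because the C6 carbonyl is a vinylogous ester and the ring A ester a vinylogous carbonate, both far less electrophilic, and the reagent does not enolise C5; attack anti to the C10 methyl is expected, but the C9 configuration is irrelevant since the hydroxyl is removed in step 13.

Step 11
Reactants: 20 C9 carbinol
Product: 22 enone ketol (6-en-8-one; 9α-OH), via allylic diol 21 (not isolated)
Conditions: NaBH4, CeCl3·7H2O, MeOH, 0 °C; then aq. oxalic acid, THF, 23 °C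
Reagents that add atoms: water O
Why: Luche 1,2-reduction of the vinylogous ester carbonyl followed by acid-induced ionisation of the allylic alcohol and hydrolysis of the resulting oxocarbenium ion (Stork–Danheiser transposition) should remove the C6 oxygen, unmask the C8 ketone and lock C5, which is then no longer α to a carbonyl.

Step 12
Reactants: 22 enone ketol
Product: 23 saturated ketol (8-one; 9α-OH)
Conditions: LiBH(s-Bu)3 (2.2 equiv), THF, −78 °C; H2O
Reagents that add atoms: none
Why: Conjugate reduction by the bulky borohydride should be favoured because the enone has no β-alkyl substituent and its carbonyl is shielded by the fully substituted C9, and neither the alkyne nor the push–pull enoate is reduced.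

Step 13
Reactants: 23 saturated ketol
Product: 24 C8 ketone (9β-H; 9α side chain)
Conditions: SmI2 (3 equiv), THF–MeOH, −78 °C
Reagents that add atoms: none
Why: Reductive cleavage of the α-hydroxy ketone by divalent samarium expels the C9 hydroxyl and gives the samarium enolate, whose protonation at C9 from the β face (anti to the C10 methyl) should give the equatorial 9α side chain, which is also the thermodynamic epimer, and the low temperature without HMPA disfavours ketyl–alkyne cyclisation.

Step 14
Reactants: 24 C8 ketone
Product: 25 C8 methoxymethylidene enol ether (E/Z mixture)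
Conditions: Ph3P(CH2OCH3)Cl, KN(SiMe3)2, THF, 0 to 23 °C
Reagents that add atoms: (methoxymethyl)triphenylphosphonium chloride COC[P+](c1ccccc1)(c1ccccc1)c1ccccc1.[Cl-]
Why: Wittig methoxymethylenation of the only ketone adds C17 as an enol ether whose geometry is inconsequential, and the basic medium keeps C9 in its equatorial configuration until the olefin is formed.

Step 15
Reactants: 25 C8 methoxymethylidene enol ether
Product: 26 keto ester aldehyde (3-oxo-4-CO2CH3; 8β-CHO; free C15 alcohol)
Conditions: 2 M HCl, THF, 23 °C
Reagents that add atoms: water O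
Why: Acid hydrolysis should cleave the enol ether to the C17 aldehyde, the silyl enol ether to the ring A β-keto ester and the silyl ether to the propargylic alcohol in one operation, and acid-catalysed enolisation equilibrates C8 to the equatorial 8β-formyl epimer, which is trans to the C9 side chain and avoids the 1,3-diaxial clash with the C10 methyl.

Step 16
Reactants: 26 keto ester aldehyde
Product: 27 C4-methylated keto ester aldehyde (4β-CH3; 4α-CO2CH3)
Conditions: K2CO3, CH3I, DMF, 23 °C
Reagents that add atoms: iodomethane CI
Why: C-Alkylation of the β-keto ester enolate of the trans-decalin should take place from the β face, away from the axial C10 methyl, so that C18 becomes equatorial and the ester (C19) axial and cis to C20, the known outcome for saturated 3-oxo-4-carboalkoxy-10-methyl-trans-decalins, while the carbonate is too weak to alkylate the aldehyde or the alcohol.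

Step 17
Reactants: 27 C4-methylated keto ester aldehyde
Product: 29 (13Z)-13-iodo-13-ene-3α,15,17,19-tetraol, via alkenylalanate 28 (not isolated)
Conditions: NaAlH2(OCH2CH2OCH3)2 (excess), THF, 0 to 23 °C; then I2, −78 °C
Reagents that add atoms: iodine II
Why: Hydride reduction should convert the C3 ketone by axial attack from the β face into the equatorial 3α-alcohol (as for 4,4-disubstituted 3-ketones) and reduce the ester and the aldehyde, while the propargylic alkoxide directs trans-hydroalumination with aluminium on C13, so that iodinolysis with retention gives the (Z)-3-iodoallylic alcohol.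

Step 18
Reactants: 29 (13Z)-13-iodo-13-ene-3α,15,17,19-tetraol
Product: 30 14-deoxy-17-hydroxyandrographolide
Conditions: PdCl2(PPh3)2 (5 mol %), CO (1 atm), K2CO3, THF, 50 °C
Reagents that add atoms: carbon monoxide [C-]#[O+]
Why: Oxidative addition of the vinyl iodide to zerovalent palladium, CO insertion and capture of the acyl complex by the cis-allylic hydroxyl (carbonylative lactonisation) should close the butenolide, the five-membered ring closure outpacing any reaction of the remote hydroxyls.

Compound list
1 | 2-methoxy-6-methylphenol | Cc1cccc(OC)c1O | starting material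
2 | 2-methoxy-6-methyl-1,4-benzoquinone | COC1=CC(=O)C=C(C)C1=O | intermediate
3 | methyl acetate | COC(C)=O | starting material
4 | acrolein | C=CC=O | starting material
5 | lithium enolate of methyl acetate | [Li+].[O-]C(=C)OC | intermediate
6 | methyl 3-hydroxypent-4-enoate (racemic) | COC(=O)CC(O)C=C | intermediate
7 | methyl 3-oxopent-4-enoate | COC(=O)CC(=O)C=C | intermediate
8 | methyl (2Z)-3-(tert-butyldimethylsilyloxy)penta-2,4-dienoate | C=C/C(O[Si](C)(C)C(C)(C)C)=C/C(=O)OC | intermediate
9 | cis-fused endo adduct: decalin with C2=C3 silyl enol ether (3-OTBS), 4β-CO2CH3 (4α-H), 5α-H, 10α-CH3, ring B 8-methoxy-7-ene-6,9-dione | COC(=O)[C@@H]1[C@@H]2C(=O)C=C(OC)C(=O)[C@]2(C)CC=C1O[Si](C)(C)C(C)(C)C | intermediate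
10 | conjugated isomer of 9: C3=C4 silyl enol ether carrying the C4 ester, 5α-H, 10α-CH3, ring B unchanged | COC(=O)C=1[C@@H]2C(=O)C=C(OC)C(=O)[C@]2(C)CCC=1O[Si](C)(C)C(C)(C)C | intermediate
11 | potassium C5=C6 enolate of 10 | COC(=O)C=1C2=C([O-])C=C(OC)C(=O)[C@]2(C)CCC=1O[Si](C)(C)C(C)(C)C.[K+] | intermediate
12 | trans-fused enedione: 5β-H epimer of 10 | COC(=O)C=1[C@H]2C(=O)C=C(OC)C(=O)[C@]2(C)CCC=1O[Si](C)(C)C(C)(C)C | intermediate
13 | tert-butyldimethyl(prop-2-yn-1-yloxy)silane | C#CCO[Si](C)(C)C(C)(C)C | starting material
14 | oxirane | C1CO1 | starting material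
15 | lithium acetylide of 13 | [Li+].[C-]#CCO[Si](C)(C)C(C)(C)C | intermediate
16 | 5-(tert-butyldimethylsilyloxy)pent-3-yn-1-ol | OCCC#CCO[Si](C)(C)C(C)(C)C | intermediate
17 | 5-bromo-1-(tert-butyldimethylsilyloxy)pent-2-yne | BrCCC#CCO[Si](C)(C)C(C)(C)C | intermediate
18 | [5-(tert-butyldimethylsilyloxy)pent-3-yn-1-yl]magnesium bromide | Br[Mg]CCC#CCO[Si](C)(C)C(C)(C)C | intermediate
19 | dichloro[5-(tert-butyldimethylsilyloxy)pent-3-yn-1-yl]cerium | Cl[Ce](Cl)CCC#CCO[Si](C)(C)C(C)(C)C | intermediate
20 | tertiary carbinol: 9α-OH, 9β-CH2CH2C≡CCH2OTBS (expected, immaterial), ring B 8-methoxy-7-en-6-one, 5β-H, ring A as in 12 | COC(=O)C=1[C@H]2C(=O)C=C(OC)[C@](O)(CCC#CCO[Si](C)(C)C(C)(C)C)[C@]2(C)CCC=1O[Si](C)(C)C(C)(C)C | intermediate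
21 | allylic diol: 6-hydroxy derivative of 20 (either C6 epimer) | COC(=O)C=1[C@H]2C(O)C=C(OC)[C@](O)(CCC#CCO[Si](C)(C)C(C)(C)C)[C@]2(C)CCC=1O[Si](C)(C)C(C)(C)C | intermediate
22 | enone ketol: ring B 6-en-8-one, 9α-OH, 9β side chain, 5β-H | COC(=O)C=1[C@H]2C=CC(=O)[C@](O)(CCC#CCO[Si](C)(C)C(C)(C)C)[C@]2(C)CCC=1O[Si](C)(C)C(C)(C)C | intermediate
23 | saturated ketol: ring B 8-one, 9α-OH, 9β side chain | COC(=O)C=1[C@H]2CCC(=O)[C@](O)(CCC#CCO[Si](C)(C)C(C)(C)C)[C@]2(C)CCC=1O[Si](C)(C)C(C)(C)C | intermediate
24 | ketone: ring B 8-one, 9β-H, equatorial 9α side chain | COC(=O)C=1[C@H]2CCC(=O)[C@@H](CCC#CCO[Si](C)(C)C(C)(C)C)[C@]2(C)CCC=1O[Si](C)(C)C(C)(C)C | intermediate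
25 | enol ether: 8-(methoxymethylidene), E/Z mixture, otherwise as 24 | COC(=O)C=1[C@H]2CCC(=COC)[C@@H](CCC#CCO[Si](C)(C)C(C)(C)C)[C@]2(C)CCC=1O[Si](C)(C)C(C)(C)C | intermediate
26 | keto ester aldehyde: 3-oxo, 4-CO2CH3 (C4 epimers and enol), 8β-CHO (8α-H), 9α-CH2CH2C≡CCH2OH, 5β-H, 10α-CH3 | COC(=O)C1[C@H]2CC[C@H](C=O)[C@@H](CCC#CCO)[C@]2(C)CCC1=O | intermediate
27 | as 26 with quaternary C4: 4β-CH3 (C18), 4α-CO2CH3 (C19) | C[C@]1(C(=O)OC)[C@H]2CC[C@H](C=O)[C@@H](CCC#CCO)[C@]2(C)CCC1=O | intermediate
28 | sodium cyclic (Z)-alkenylalanate (Al on C13 and O15; the other hydroxyls are drawn free, in the flask they are aluminium alkoxides) | C[C@]1(CO)[C@H]2CC[C@H](CO)[C@@H](CCC3=CCO[Al-]3(OCCOC)OCCOC)[C@]2(C)CC[C@H]1O.[Na+] | intermediate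
29 | (13Z)-13-iodo-16-norlabd-13-ene-3α,15,17,19-tetraol with 5β-H, 8α-H, 9β-H, 10α-CH3 | C[C@]1(CO)[C@H]2CC[C@H](CO)[C@@H](CC/C(I)=C/CO)[C@]2(C)CC[C@H]1O | intermediate
30 | 14-deoxy-17-hydroxyandrographolide | C[C@]1(CO)[C@H]2CC[C@H](CO)[C@@H](CCC3=CCOC3=O)[C@]2(C)CC[C@H]1O | target

Total step count: 18.
Longest linear sequence: 15 steps (steps 2 to 7 and 10 to 18, from methyl acetate and acrolein); step 1 and steps 8 and 9 are side branches.

Steps most likely to fail

Step 7. The protonation may show poor facial selectivity, or the strained trans isomer may epimerise again before the C6 carbonyl is reduced. The fallback sets C5 by hydrogenation after the C6 oxygen has been removed. From 10, KN(SiMe3)2 and PhNTf2 give the dienyl triflate F1. Palladium-catalysed formate reduction (Pd(OAc)2, PPh3, HCO2H, Bu3N, DMF) gives the dienone F2. Hydrogenation of its C5=C6 bond over Pd/C from the face opposite the C10 methyl gives the trans-fused α-methoxy enone F3, in which C9 is the only ketone. Addition of organocerium reagent 19 gives the carbinol F4, and hydrolysis of its enol ether with aqueous oxalic acid comes back to the route at saturated ketol 23, so that steps 10 to 12 are bypassed as well.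

Step 10. The organometallic may also attack the C6 carbonyl, or enolise C5 and scramble the ring fusion. The fallback replaces inherent carbonyl discrimination by protection. From 10, TBSOTf and Et3N convert the C6 ketone into the bis(silyl) dienol ether F5 (C5=C6–OTBS), which leaves C9 as the only carbonyl. Organocerium reagent 19 then gives the carbinol F6. Protonolysis of its electron-rich dienol ether with AcOH–THF–H2O, under which the push–pull ring A enol ether and the alkyl silyl ether are much slower to react, protonates C5 from the β face and comes back to the route at carbinol 20; this sequence also takes the place of step 7.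

Step 5. One-point coordination of the Lewis acid at the more basic C6 carbonyl would reverse the regiochemistry and erode face selectivity, and desilylation of the diene could divert the reaction to a Michael addition. The fallback masks C6 before the cycloaddition. From phenol 1, oxidation with PhI(OAc)2 in CH3OH gives the quinone monoketal 2,4,4-trimethoxy-6-methylcyclohexa-2,5-dien-1-one F7, in which only the C9 carbonyl can bind the catalyst. Its BINOL–TiCl2-catalysed Diels–Alder reaction with diene 8 (a known reaction type for quinone monoketals) gives the ketal adduct F8. Brief treatment with wet silica gel hydrolyses the allylic dimethyl ketal and comes back to the route at adduct 9.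

Further compounds
F1 | step 7 | dienyl triflate (C5=C6 enol triflate of 10) | COC(=O)C=1C2=C(OS(=O)(=O)C(F)(F)F)C=C(OC)C(=O)[C@]2(C)CCC=1O[Si](C)(C)C(C)(C)C
F2 | step 7 | dienone (C5=C6–C7=C8(OCH3)–C9=O, ring A as in 10) | COC(=O)C=1C2=CC=C(OC)C(=O)[C@]2(C)CCC=1O[Si](C)(C)C(C)(C)C
F3 | step 7 | trans-fused α-methoxy enone (5β-H, C6 as CH2, 8-methoxy-7-en-9-one) | COC(=O)C=1[C@H]2CC=C(OC)C(=O)[C@]2(C)CCC=1O[Si](C)(C)C(C)(C)C
F4 | step 7 | carbinol (9α-OH, 9β side chain, C7=C8 methyl enol ether) | COC(=O)C=1[C@H]2CC=C(OC)[C@](O)(CCC#CCO[Si](C)(C)C(C)(C)C)[C@]2(C)CCC=1O[Si](C)(C)C(C)(C)C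
F5 | step 10 | bis(silyl) dienol ether (C5=C6–OTBS, C9 ketone) | COC(=O)C=1C2=C(O[Si](C)(C)C(C)(C)C)C=C(OC)C(=O)[C@]2(C)CCC=1O[Si](C)(C)C(C)(C)C
F6 | step 10 | carbinol (9α-OH, 9β side chain, C5=C6–OTBS) | COC(=O)C=1C2=C(O[Si](C)(C)C(C)(C)C)C=C(OC)[C@](O)(CCC#CCO[Si](C)(C)C(C)(C)C)[C@]2(C)CCC=1O[Si](C)(C)C(C)(C)C
F7 | step 5 | 2,4,4-trimethoxy-6-methylcyclohexa-2,5-dien-1-one | COC1=CC(OC)(OC)C=C(C)C1=O
F8 | step 5 | ketal adduct (6,6-dimethoxy analogue of 9) | COC(=O)[C@@H]1[C@@H]2C(OC)(OC)C=C(OC)C(=O)[C@]2(C)CC=C1O[Si](C)(C)C(C)(C)C
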